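(Readings and results come from a simulation from invented constants, and the scatter is random.)

Sunday's run is slow to get going: target reads 0.5% at 2.50 min and 3.3% at 8.00 min. The lag fits a carrier charged as spent carrier, which must take up salt before it can act on substrate.

| flask | substrate | salt in the second phase | spent carrier | remark | volume of the second phase over the first |
|---|---|---|---|---|---|
| Sunday's | 1.7 M | 0.807 M | 85 mM | run made earlier |  |
| flask | 0.85 M | 0.807 M | 85 mM |  | 1.0 |

Sunday's run (percent of the substrate charged)

| time / min | target / % | substrate / % |
|---|---|---|
| 0.667 | 0 | 99.8 |
| 1.00 | 0.3 | 99.8 |
| 1.50 | 0.3 | 99.3 |
| 2.50 | 0.5 | 99.4 |
| 5.00 | 1.4 | 98.6 |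
| 8.00 | 3.3 | 97.1 |

(each reading ± 0.3 percentage points)

- in the second phase: salt in the second phase, spent salt in the second phase; everything else is in the first
- charges count per volume of the first phase; a concentration in a rate is the amount of a species over the volume of its own phase; every rate counts per litre of the first phase
- candidate steps: spent carrier + salt in the second phase <-> fresh carrier + spent salt in the second phase; substrate + fresh carrier <-> target + spent carrier
- the earlier runs hold the two phases in the same ratio of volumes as the flask asked about
- no earlier run changes the charge of spent carrier; that part of a forecast is a guess

- apparent order in spent carrier when 20% of the substrate are converted (percent change of the rate of making target for one percent more spent carrier charged)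
- factor on the rate of making target when 20% of the substrate are converted if spent carrier is charged twice over

Once fresh carrier is made as fast as it is used (the steady-state approximation), dividing the two forward rates removes time: c(fresh carrier)/c(spent carrier) = k(salt)·c(salt)/(k(substrate)·c(substrate)). The readings don't separate the two constants, so I take 0.0425 M of the carrier as fresh, half of the charge.

Each target and each fresh carrier costs one salt, so I reckon that at 20% conversion in this flask 0.595 M of salt remains. The salt toll, fresh carrier over salt left, is then 7.15%. Taking the rate as equally sensitive to both steps, I reckon an order of 0.964 and a doubling factor of 1.93.

The forecast gives an order of 0.95 (0.78 to 1), lower than mine, and a factor of 1.9 (1.68 to 2), calling the rate “first order in carrier” before a correction for salt held as fresh carrier.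

The flask gives an order of 0.94 and a factor of 1.87.

    spent carrier + salt in the second phase ⇌ fresh carrier + spent salt in the second phase (K = 3.00, k = 0.210 M⁻¹ min⁻¹)
    substrate + fresh carrier ⇌ target + spent carrier (K = 1.20, k = 0.210 M⁻¹ min⁻¹)

At 25.0 min, before the 32.1 min at which it reaches 20% conversion, this flask holds 48.7% of its carrier as fresh, with fresh carrier made 1.01 times as fast as it is used. One percent more on both constants of the salt step raises the rate by 0.55 percent. Taking that share of the toll of 7.15% from one gives an order of 0.961, against the flask's 0.94.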